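**Plan**
- Retrosynthetic cuts, in order: O8–CH3; O1–C8a of the pyranone ring C (key step); C2–C3 (enolate aroylation); C4–C4a (Friedel–Crafts acetylation).
- Forward: ring A is bought as methoxyhydroquinone and ring B as 2,3,4-trimethoxybenzoic acid; acetylation and C-aroylation join them as a 1,3-diketone on a free hydroquinone.
- Ring C is closed last and oxidatively: the hydroquinone becomes a 2-acyl-1,4-benzoquinone and the diketone enol oxygen adds to it (polarity reversal of C8a, normally a nucleophilic arene carbon); O8 is then methylated.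
- Enabling feature: O5 and O8 are para on ring A (a latent C5/C8 quinone), and C8a, which carries O1, lies between C8 and the acyl-bearing C4a, i.e. at C3 of a 2-acylquinone, β to both C4=O and C5=O.
- Consequence: O1 comes from the diketone and not from a ring-A phenol, so the 5,6,7-isomer cannot form and no selective demethylation is needed; O5 stays free because it is chelated to C4=O.
- Stereochemistry: the target has no stereocentre, so nothing has to be set.

Key step: step 4

Remark: serpyllin is achiral (no stereocentre, freely rotating C2–C1' bond), so "single enantiomer" is taken to mean the constitution as drawn.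

**Step 1**
Reactants: 1 2-methoxybenzene-1,4-diol (methoxyhydroquinone)
Product: 2 1-(2,5-dihydroxy-4-methoxyphenyl)ethan-1-one
Conditions: AcOH (1.5 equiv), BF3·OEt2 (3 equiv, neat), 90 °C, Ar; then H2O, 50 °C
Reagents that add atoms: acetic acid, CC(=O)O
Why: Friedel–Crafts (Nencki-type) C-acylation of a phenol with a carboxylic acid in BF3·OEt2 should go to C5 of 1, the only ring position that is para to the methoxy group, ortho to a hydroxyl and unhindered, and the chelated ortho-hydroxy ketone is the thermodynamic sink.

**Step 2**
Reactants: 3 2,3,4-trimethoxybenzoic acid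
Product: 4 2,3,4-trimethoxybenzoyl chloride
Conditions: (COCl)2 (1.3 equiv), DMF (cat.), CH2Cl2, 0 °C to rt; evaporate, use crude
Reagents that add atoms: oxalyl chloride, O=C(Cl)C(Cl)=O
Why: Vilsmeier-catalysed conversion of a carboxylic acid into its chloride, to which the three aryl methyl ethers are inert and from which the volatile by-products leave on evaporation.

**Step 3**
Reactants: 2 1-(2,5-dihydroxy-4-methoxyphenyl)ethan-1-one; 4 2,3,4-trimethoxybenzoyl chloride
Product: 5 1-(2,5-dihydroxy-4-methoxyphenyl)-3-(2,3,4-trimethoxyphenyl)propane-1,3-dione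
Conditions: LiHMDS (4.2 equiv), degassed THF, −78 to −10 °C, Ar; then 4 (1.0 equiv), −78 °C to rt; sat. aq NH4Cl, 0 °C
Reagents that add atoms: none
Why: Claisen-type C-aroylation of the lithium polyanion of an ortho-hydroxyacetophenone, in which both phenols are held as aggregated lithium phenoxides, the ketone enolate carbon is the most nucleophilic site for the single equivalent of 4, one equivalent of base is kept for the more acidic product, and the mild quench avoids acid-catalysed cyclodehydration through the 2-hydroxyl.

**Step 4**
Reactants: 5 1-(2,5-dihydroxy-4-methoxyphenyl)-3-(2,3,4-trimethoxyphenyl)propane-1,3-dione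
Product: 8 5,8-dihydroxy-7-methoxy-2-(2,3,4-trimethoxyphenyl)-4H-chromen-4-one, via acylquinone 6 (not isolated), via flavonequinone 7 (not isolated)
Conditions: Ag2O (2.5 equiv), MgSO4, CH2Cl2 (0.01 M), rt, dark, Ar; filter; then Na2S2O4, H2O/EtOAc, rt
Reagents that add atoms: none
Why: Proposed new method: Ag2O should dehydrogenate the hydroquinone ring of 5 (by far its most easily oxidised site) to the 2-acyl-1,4-benzoquinone 6, in which the ring carbon next to the acyl-bearing carbon (future C8a) is β to both the side-chain carbonyl (future C4) and a quinone carbonyl (future C5), so that the distal oxygen of the Z-enol of the 1,3-diketone adds to it and the adduct tautomerises to the aromatic hydroquinone 8; excess oxidant then takes 8 on to the flavonequinone 7, and dithionite in the work-up returns all material to 8. The closest known reaction types are the conjugate addition of O-, N-, S- and C-nucleophiles to C3 of 2-acyl-1,4-benzoquinones generated from acylhydroquinones and the closure of (2-hydroxybenzoyl)-1,4-benzoquinones to hydroxyxanthones; new here is a 1,3-diketone enol oxygen as the nucleophile, building a chromone. Ring C closes by a 6-endo-trig oxa-Michael addition (equivalently an oxa-6π electrocyclisation of the 1-oxatriene tautomer followed by enolisation), which forms O1–C8a. No stereocentre is formed. The step needs O–C bond formation at C8a and not at the other quinone carbons or between molecules: the tether reaches only the two ring atoms flanking the acyl-bearing carbon, addition to the quinone carbonyl on the other side is a reversible hemiketalisation whereas addition at C8a is made irreversible by aromatisation, the remaining quinone CH is out of reach and deactivated by the vinylogous-ester methoxy group, and high dilution suppresses intermolecular Michael addition of the diketone carbon. O5 (chelated to C4=O) and O8 (free) leave the step already differentiated.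

**Step 5**
Reactants: 8 5,8-dihydroxy-7-methoxy-2-(2,3,4-trimethoxyphenyl)-4H-chromen-4-one
Product: 9 serpyllin, 5-hydroxy-7,8-dimethoxy-2-(2,3,4-trimethoxyphenyl)-4H-chromen-4-one
Conditions: Me2SO4 (1.05 equiv), K2CO3 (1.5 equiv), degassed acetone, rt to 40 °C, Ar
Reagents that add atoms: dimethyl sulfate, COS(=O)(=O)OC
Why: Williamson O-methylation under weak base should take the free, more acidic 8-OH and leave the 5-OH that is hydrogen-bonded to the C4 carbonyl, the usual selectivity in partial methylation of 5-hydroxyflavones, while exclusion of air prevents autoxidation of the hydroquinone to 7.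

**Compound list**
1 | 2-methoxybenzene-1,4-diol (methoxyhydroquinone) | COc1cc(O)ccc1O | starting material
2 | 1-(2,5-dihydroxy-4-methoxyphenyl)ethan-1-one | CC(=O)c1cc(O)c(OC)cc1O | intermediate
3 | 2,3,4-trimethoxybenzoic acid | COc1ccc(C(=O)O)c(OC)c1OC | starting material
4 | 2,3,4-trimethoxybenzoyl chloride | COc1ccc(C(Cl)=O)c(OC)c1OC | intermediate
5 | 1-(2,5-dihydroxy-4-methoxyphenyl)-3-(2,3,4-trimethoxyphenyl)propane-1,3-dione | COc1ccc(C(=O)CC(=O)c2cc(O)c(OC)cc2O)c(OC)c1OC | intermediate
6 | 2-methoxy-5-[3-oxo-3-(2,3,4-trimethoxyphenyl)propanoyl]cyclohexa-2,5-diene-1,4-dione (acylquinone) | COC1=CC(=O)C(C(=O)CC(=O)c2ccc(OC)c(OC)c2OC)=CC1=O | intermediate (not isolated)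
7 | 7-methoxy-2-(2,3,4-trimethoxyphenyl)-4H-chromene-4,5,8-trione (flavonequinone) | COC1=CC(=O)C2=C(OC(=CC2=O)c2ccc(OC)c(OC)c2OC)C1=O | intermediate (not isolated)
8 | 5,8-dihydroxy-7-methoxy-2-(2,3,4-trimethoxyphenyl)-4H-chromen-4-one | COc1ccc(-c2cc(=O)c3c(O)cc(OC)c(O)c3o2)c(OC)c1OC | intermediate
9 | serpyllin, 5-hydroxy-7,8-dimethoxy-2-(2,3,4-trimethoxyphenyl)-4H-chromen-4-one | COc1ccc(-c2cc(=O)c3c(O)cc(OC)c(OC)c3o2)c(OC)c1OC | target

**Step count**
Total steps: 5. Longest linear sequence: 4 (steps 1, 3, 4, 5); step 2 is a one-step branch.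

**Steps most likely to fail**

Step 4 (Proposed new method). The acylquinone may be consumed by intermolecular Michael addition of the diketone carbon (oligomerisation), or may rest in the reversible carbonyl adduct or decompose before ring closure. The fallback uses known chemistry, sets out from 4 and comes back at 8. Commercial 1-(2,6-dihydroxy-4-methoxyphenyl)ethan-1-one F1 would be C-aroylated with 4 as its lithium polyanion (LiHMDS, THF) to 1-(2,6-dihydroxy-4-methoxyphenyl)-3-(2,3,4-trimethoxyphenyl)propane-1,3-dione F2. Cyclodehydration (H2SO4, AcOH, 95 °C; both hydroxyls give the same flavone) should give 5-hydroxy-7-methoxy-2-(2,3,4-trimethoxyphenyl)-4H-chromen-4-one F3. Elbs persulfate oxidation (K2S2O8, aq KOH/pyridine, rt) should attack para to the 5-phenoxide and give 5-hydroxy-7-methoxy-4-oxo-2-(2,3,4-trimethoxyphenyl)-4H-chromen-8-yl hydrogen sulfate F4, formed as its potassium salt. Brief acid hydrolysis (aq HCl, Na2SO3, 80 °C) should then give 8.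

Step 3. The unchelated 5-phenoxide may be O-aroylated, double acylation may occur, or the electron-rich polyanion may be oxidised by traces of air. The fallback is a Baker–Venkataraman sequence that sets out from 2 and 4 and comes back at 5. Compound 2 would be bis-aroylated with 4 (2.2 equiv, pyridine, DMAP cat.) to 2-acetyl-5-methoxy-1,4-phenylene bis(2,3,4-trimethoxybenzoate) F5. Intramolecular O-to-C acyl transfer (KOH, pyridine, 50 °C) should give 4-hydroxy-2-methoxy-5-[3-oxo-3-(2,3,4-trimethoxyphenyl)propanoyl]phenyl 2,3,4-trimethoxybenzoate F6. Mild hydrolysis of the remaining aryl ester (K2CO3, MeOH/H2O, rt, Ar) should give 5.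

Step 5. Chemoselectivity may be lost (methylation of the chelated 5-OH as well), or the hydroquinone may autoxidise under base. The fallback sets out from 8 and comes back at 9. Exhaustive methylation (Me2SO4 excess, K2CO3, acetone, reflux) should give 5,7,8-trimethoxy-2-(2,3,4-trimethoxyphenyl)-4H-chromen-4-one F7. Chelation-directed cleavage of the methoxy group peri to the carbonyl (BCl3, 1.1 equiv, CH2Cl2, −78 to 0 °C) should then give 9.

**Further compounds**
F1 | step 4 | 1-(2,6-dihydroxy-4-methoxyphenyl)ethan-1-one | CC(=O)c1c(O)cc(OC)cc1O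
F2 | step 4 | 1-(2,6-dihydroxy-4-methoxyphenyl)-3-(2,3,4-trimethoxyphenyl)propane-1,3-dione | COc1ccc(C(=O)CC(=O)c2c(O)cc(OC)cc2O)c(OC)c1OC
F3 | step 4 | 5-hydroxy-7-methoxy-2-(2,3,4-trimethoxyphenyl)-4H-chromen-4-one | COc1ccc(-c2cc(=O)c3c(O)cc(OC)cc3o2)c(OC)c1OC
F4 | step 4 | 5-hydroxy-7-methoxy-4-oxo-2-(2,3,4-trimethoxyphenyl)-4H-chromen-8-yl hydrogen sulfate | COc1ccc(-c2cc(=O)c3c(O)cc(OC)c(OS(=O)(=O)O)c3o2)c(OC)c1OC
F5 | step 3 | 2-acetyl-5-methoxy-1,4-phenylene bis(2,3,4-trimethoxybenzoate) | CC(=O)c1cc(OC(=O)c2ccc(OC)c(OC)c2OC)c(OC)cc1OC(=O)c1ccc(OC)c(OC)c1OC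
F6 | step 3 | 4-hydroxy-2-methoxy-5-[3-oxo-3-(2,3,4-trimethoxyphenyl)propanoyl]phenyl 2,3,4-trimethoxybenzoate | COc1ccc(C(=O)CC(=O)c2cc(OC(=O)c3ccc(OC)c(OC)c3OC)c(OC)cc2O)c(OC)c1OC
F7 | step 5 | 5,7,8-trimethoxy-2-(2,3,4-trimethoxyphenyl)-4H-chromen-4-one | COc1ccc(-c2cc(=O)c3c(OC)cc(OC)c(OC)c3o2)c(OC)c1OC
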